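## The problem

19 is a cyclobutane in which C1 and C3 each carry a 2,4-dihydroxybenzoyl group and C2 and C4 each carry a phenyl group; formally it is the head-to-tail dimer of a chalcone. All four ring carbons are stereogenic, and the isomer required is the all-trans one: each aroyl group is trans to both neighbouring phenyl groups, so the two aroyl groups are cis to each other across the ring, and so are the two phenyl groups. This isomer has mirror planes through C1/C3 and through C2/C4, so it is achiral and chiral intermediates can be racemic. C1 and C3 are α to ketones and the all-trans arrangement is the thermodynamic one, so these two centres can be corrected with base late in the route. C2 and C4 carry no acidifying group, so their cis relationship cannot be repaired once set, and the first of them to be made has to direct the second. The groups that need care are the four phenols (masked until the last step), cyclobutene intermediates with an ester and a phenyl group on their sp3 carbons (they can open to dienes on warming), and 2-oxocyclobutanecarboxylate enolates (they can be cleaved by nucleophiles). The feature that invites a one-carbon insertion is that phenyl-bearing C4 lies between the carbonyl-bearing carbons C1 and C3, while C1–C2–C3 with its two carboxyl carbons maps onto a 3-oxoglutarate chain whose ketone carbon (C2) survives as an enol handle for the second phenyl group.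

## Retrosynthesis

**19 from 18.** The four phenolic O–H bonds are traced back to methoxymethyl ethers. The phenols have to be masked during the organolithium step, and an acetal that falls off in dilute acid is preferred to methyl ethers, whose cleavage would need a strong Lewis acid on a cyclobutane with vicinal aryl and acyl groups. The all-trans centres of 18 are the thermodynamic ones, so acid cannot erode them.

**18 from 14 and 17.** Both aryl–carbonyl bonds are cut. The aryllithium 17 comes from bromide 16 by halogen–lithium exchange, and 16 from 15 by protection. The neighbouring cut, electrophilic acylation of a resorcinol derivative by a diacid chloride, would again need a Lewis acid and offers no stop against ring opening. The Weinreb amide 14 stops cleanly at the ketone, and the reaction is the same on both arms of a symmetrical substrate. The forward step must add a hindered aryl nucleophile twice without enolising the amide.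

**14 from 13.** The two C–N bonds are made directly from the methyl esters, so no acid stage is needed. 13 is the symmetrical all-trans diester and carries the whole stereochemical content of the target.

**13 from 12.** Only the configuration at C1 changes. 12 has its C1 ester cis to both phenyl groups, and reversible enolisation moves it to the uncrowded all-trans arrangement. This is what allows the hydrogenation before it to be judged only by what it does at C2.

**12 from 11.** The C1–H and C2–H bonds are cut, which leaves the tetrasubstituted cyclobutene 11 with the second phenyl group already on sp2 C2. The neighbouring option forms the C2–phenyl bond last, by conjugate addition of the phenyl group of 10 to a cyclobutene ester without a C2 substituent (F1 in the fallbacks). That option was weighed and set aside for the main line: the phenyl group would have to enter on the face that carries the C4 phenyl, with the metal sitting on C1 next to that phenyl group. In 11 the same steric ranking works in the desired direction, because the small reagent (hydrogen) must arrive anti to the C4 phenyl, the larger of the two groups on the sp3 carbons. The forward step must deliver hydrogen to that face.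

**11 from 9 and 10.** The C2–phenyl bond is cut at an sp2 carbon, where no stereochemistry is at stake. A β-sulfonyloxy enoate is among the most reactive partners for cross-coupling with boronic acid 10.

**9 from 7.** The enol triflate is taken back to the silyl enol ether 7 through the enolate 8, so the oxygen that the ring-forming step leaves on C2 is used directly as the leaving group. The forward step must trap a strained β-keto ester enolate on oxygen before anything else happens to it.

**7 from 3 and 6 (key disconnection).** The C4–C3 and C4–C1 bonds are cut, which removes C4 as a benzylidene unit. The neighbouring [2+2] cuts would pair two electron-poor π systems of mismatched polarity, and light-driven dimerisation would not give the required relationship of the phenyl groups. The [3+1] cut instead joins a nucleophilic carbon that also carries a leaving group (the ylide carbon of 6) to the two electrophilic termini of a copper enolcarbene derived from 3. The precursors are an acyclic diazo ester and a benzyl sulfonium ylide, with no ring and no stereocentre. The forward step must form two C–C bonds, a four-membered ring and two stereocentres, and the ylide must attack at the vinylogous carbon first.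

**3 from 2 from 1; 6 from 5 from 4.** The enoldiazo ester 3 is the O-silyl enol ether of the diazo ketone 2, which is the mono-diazo-transfer product of 1. A bulky silyl group is chosen for hydrolytic stability and to shield the carbene carbon. The ylide 6 is the conjugate base of sulfonium salt 5, made by S-alkylation of the simplest dialkyl sulfide with 4. A non-coordinating counter-ion is chosen so that no halide reaches the copper catalyst.

## Roads not taken

**Alternative 1:** The cut is made inside the two phenyl rings. Each is taken back to an ethynyl group on the cyclobutane and a four-carbon diene, so the precursors are the all-trans diethynyl diketone A1 and buta-1,3-diene A2.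
- Forward key step: a low-valent cobalt–diphosphine catalyst would add A2 across each alkyne in a [4+2] sense to give the bis(cyclohexa-1,4-dienyl) compound A3 (two C–C bonds per new ring). Dehydrogenation would then give the phenyl groups, and the methyl ethers would be cleaved last.
- Merits: the conditions are neutral and mild, the ring stereocentres are not touched while the arenes are made, and the slim ethynyl groups should let the all-trans ring isomer of A1 dominate at equilibrium.
- Weak points: phenyl is the one substituent of the target that can simply be bought, so building it twice adds a cycloaddition and an oxidation per ring without removing any difficulty. The hard part, a cyclobutane with four substituents in the all-trans pattern, is moved back into A1 and not solved. Dehydrogenation beside enolisable aryl ketones and cleavage of four methyl ethers add risk.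
- Comparison: this road is longer than the chosen plan and leaves the ring construction open. In its favour, the cis relationship of the two future phenyl groups is not at stake in its key step, whereas the chosen plan has to win that relationship in step 7.

**Alternative 2:** Both C–phenyl bonds are cut, back to cis-N1,N3-di(quinolin-8-yl)cyclobutane-1,3-dicarboxamide A4 and iodobenzene A5.
- Forward key step: palladium-catalysed, amide-directed C–H arylation with a silver carboxylate as halide acceptor would phenylate C2 and C4, each on the face of the two directing amides, to give the all-cis diamide A6. Removal of the auxiliaries and base epimerisation of both carboxyl-bearing centres (the same thermodynamic drive as step 8) would lead into steps 9–12.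
- Merits: the reaction class is established on cyclobutane carboxamides and the ring is bought. Both phenyl groups are delivered cis to the same amides, so the one relationship that cannot be repaired is fixed by the mechanism. Few steps are needed to reach the diphenyl core.
- Weak points: the second arylation must place a phenyl group on a face that already carries three substituents. Cleavage of two hindered secondary aryl amides usually needs activation and forcing conditions. Two auxiliaries are installed and discarded.
- Comparison: in certainty of the C2/C4 relationship, and probably in step count, this road is better than the chosen plan. The chosen plan sets against it that ring and first stereocentre are built in one catalytic step from acyclic bulk chemicals, that no directing auxiliary is needed, and that in 9 the two phenyl-bearing positions are chemically distinct, so unsymmetrical diaryl analogues are open. It pays for this with an unproven step 4 and a facial-selectivity risk in step 7.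

**Alternative 3:** One ester-bearing ring carbon is cut from both phenyl-bearing carbons. The precursors are the cyclopropene ester A7 and ethyl diazoacetate A8.
- Forward key step: copper-catalysed carbene addition across the C=C bond of A7 would give the bicyclobutane diester A9, whose four peripheral bonds are the target ring. Reductive cleavage of the central bond between the two phenyl-bearing carbons would then give a 2,4-diphenylcyclobutane-1,3-dicarboxylate.
- Merits: it is very short, all four ring carbons carry their final substituents after the key step, and the sequence is symmetrical.
- Weak points: the double bond of A7 is hindered, cyclopropenes open to vinylcarbenes under the same catalysts, and exo/endo ester isomers are to be expected. Bicyclobutanes with aryl groups on the central bond isomerise to butadienes on mild heating. The reduction that cleaves the central bond creates both phenyl-bearing stereocentres at once, and whether the two hydrogens arrive on the same face depends on the reduction mechanism, with no substituent to bias it.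
- Comparison: on paper this is shorter than the chosen plan, and it is no worse in the thermal fragility of its intermediates, since the chosen plan also handles labile cyclobutenes. The chosen plan sets against it that each stereocentre is formed in a separate step with an identifiable controlling element, and that its ring-forming step leaves a functional handle, not a bond that must be reduced blind.

Key step: step 4

Remark (assumption on the chemistry): the target SMILES is read as the achiral all-trans isomer, so every chiral intermediate is a racemate and descriptors such as (3R*,4S*) are relative; 3 is drawn as the Z enol ether expected from the silylation, and the E isomer would enter step 4 through the same copper carbene.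

## Route

Step 1
Reactants: 1 dimethyl 3-oxopentanedioate (dimethyl 3-oxoglutarate)
Product: 2 dimethyl 2-diazo-3-oxopentanedioate
Conditions: 4-acetamidobenzenesulfonyl azide (1.0 equiv), Et3N, MeCN, 0 → 20 °C
Reagents that add atoms: 4-acetamidobenzenesulfonyl azide, CC(=O)Nc1ccc(cc1)S(=O)(=O)N=[N+]=[N-]
Why: Regitz diazo transfer to a methylene flanked by ketone and ester; one equivalent of azide is used because the first diazo group lowers the acidity of the remaining methylene, which should hold the reaction at the mono-diazo stage.

Step 2
Reactants: 2 dimethyl 2-diazo-3-oxopentanedioate
Product: 3 dimethyl (Z)-2-diazo-3-[(triisopropylsilyl)oxy]pent-3-enedioate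
Conditions: TIPSOTf, Et3N, CH2Cl2, 0 °C
Reagents that add atoms: triisopropylsilyl trifluoromethanesulfonate, CC(C)[Si](OS(=O)(=O)C(F)(F)F)(C(C)C)C(C)C
Why: Soft enolisation and O-silylation of the remaining β-keto ester methylene, the standard way to silyl enoldiazo esters; the diazo carbon has no proton, so only the C3=C4 enol ether can form. The product is kept cold and used promptly.

Step 3
Reactants: 4 benzyl bromide
Product: 5 benzyldimethylsulfonium tetrafluoroborate
Conditions: Me2S, AgBF4, acetone, 0 → 20 °C, dark
Reagents that add atoms: dimethyl sulfide, CSC; silver tetrafluoroborate, [Ag+].F[B-](F)(F)F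
Why: S-Alkylation of a dialkyl sulfide by a benzylic halide, driven by precipitation of AgBr; it gives the halide-free salt directly.

Step 4
Reactants: 3 dimethyl (Z)-2-diazo-3-[(triisopropylsilyl)oxy]pent-3-enedioate; 5 benzyldimethylsulfonium tetrafluoroborate
Product: 7 dimethyl (3R*,4S*)-4-phenyl-2-[(triisopropylsilyl)oxy]cyclobut-1-ene-1,3-dicarboxylate, via dimethylsulfonium benzylide 6 (not isolated)
Conditions: 5 (1.3 equiv), KN(SiMe3)2 (1.25 equiv), THF, −78 °C; cannulated cold into 3, Cu(MeCN)4BF4 (5 mol %), CH2Cl2, −40 → 0 °C
Reagents that add atoms: none
Why: Proposed new method: Cu(MeCN)4BF4 should expel N2 from 3 to give a copper enolcarbene whose vinylogous carbon (C4 of 3) is electrophilic in the manner of a metal-bound oxyallyl cation; the carbanion carbon of 6 is expected to add there, and the vinylcopper carbon so formed then displaces dimethyl sulfide from the benzylic sulfonium carbon, which makes the second C–C bond and frees the catalyst. The closest known reaction type is the monovalent-copper-catalysed [3+1] cycloaddition of silyl enoldiazoacetates with acyl-stabilised sulfonium ylides to 2-silyloxycyclobut-1-ene-1-carboxylates; new here are the semi-stabilised benzyl ylide and the ester on the vinylogous carbon. The cyclobutene closes by a 4-exo-tet intramolecular SN2 displacement at a benzylic carbon, with inversion there. C3 and C4 of 7 arise together in the addition, and by analogy with other substituted enoldiazo esters the trans isomer is expected after the inverting closure; because C3–H is acidic and can equilibrate in steps 5 and 6 the cis isomer would converge, and because 19 is achiral no chiral ligand is needed. The selectivity the step needs is attack at the vinylogous carbon and not at the carbene carbon, which would end in an alkene by loss of dimethyl sulfide; the carbene carbon is flanked by its own ester and by the triisopropylsilyloxy group, which is why the bulkiest common silyl group was chosen. Side reactions of 6 (Sommelet–Hauser rearrangement through the methylide tautomer, self-condensation) are held back by forming it with a slight deficit of base at −78 °C and adding it cold, and the tetrafluoroborate salt keeps halide away from copper. The product is worked up and stored cold because 3-ester-4-phenylcyclobutenes can open to dienes.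

Step 5
Reactants: 7 dimethyl (3R*,4S*)-4-phenyl-2-[(triisopropylsilyl)oxy]cyclobut-1-ene-1,3-dicarboxylate
Product: 9 dimethyl (3R*,4S*)-4-phenyl-2-{[(trifluoromethyl)sulfonyl]oxy}cyclobut-1-ene-1,3-dicarboxylate, via tetrabutylammonium cyclobutenolate 8 (not isolated)
Conditions: Bu4NF (1.05 equiv), THF, −78 °C; then PhNTf2, −78 → 0 °C
Reagents that add atoms: N-phenylbis(trifluoromethanesulfonimide), O=S(=O)(N(c1ccccc1)S(=O)(=O)C(F)(F)F)C(F)(F)F; tetrabutylammonium fluoride, CCCC[N+](CCCC)(CCCC)CCCC.[F-] (counter-ion of 8 only)
Why: Fluoride cleaves the Si–O bond of the silyl enol ether and the liberated enolate is sulfonylated on oxygen by the triflimide, a known one-flask conversion of silyl enol ethers into enol triflates. The acidic C3–H can equilibrate here and in step 6, so the C3 ester should settle trans to the C4 phenyl whatever step 4 delivered.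

Step 6
Reactants: 9 dimethyl (3R*,4S*)-4-phenyl-2-{[(trifluoromethyl)sulfonyl]oxy}cyclobut-1-ene-1,3-dicarboxylate; 10 phenylboronic acid
Product: 11 dimethyl (3R*,4S*)-2,4-diphenylcyclobut-1-ene-1,3-dicarboxylate
Conditions: Pd(OAc)2 (3 mol %), SPhos, K3PO4, THF/H2O, 20 °C
Reagents that add atoms: none
Why: Suzuki–Miyaura coupling of a β-sulfonyloxy enoate, an activated vinyl electrophile for oxidative addition to zerovalent palladium; an active ligand is used so that the coupling runs at room temperature, below the range in which the cyclobutene could open.

Step 7
Reactants: 11 dimethyl (3R*,4S*)-2,4-diphenylcyclobut-1-ene-1,3-dicarboxylate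
Product: 12 dimethyl (1α,2α,3β,4α)-2,4-diphenylcyclobutane-1,3-dicarboxylate (meso; C1 ester cis to both phenyl groups)
Conditions: H2 (1 atm), Pd/C, EtOAc, 0 → 20 °C
Reagents that add atoms: none
Why: Heterogeneous syn-hydrogenation of the strained tetrasubstituted C1=C2 bond; the catalyst should bind the face anti to the C4 phenyl (the larger of the two groups on the sp3 carbons, the smaller C3 ester lying on the other face), which puts the new C2–H trans and the C2 phenyl cis to the C4 phenyl and leaves the C1 ester cis to both phenyl groups. C1 is corrected in step 8; C2 is final.

Step 8
Reactants: 12 dimethyl (1α,2α,3β,4α)-2,4-diphenylcyclobutane-1,3-dicarboxylate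
Product: 13 dimethyl (1α,2β,3α,4β)-2,4-diphenylcyclobutane-1,3-dicarboxylate (all-trans, meso)
Conditions: NaOMe (0.3 equiv), MeOH, 40 °C
Reagents that add atoms: none
Why: Base-mediated epimerisation through the ester enolate; the C1 ester leaves the face it shares with two phenyl groups, and the all-trans isomer, with every substituent trans to its neighbours, is the thermodynamic sink. C2 and C4 are not acidic and are untouched.

Step 9
Reactants: 13 dimethyl (1α,2β,3α,4β)-2,4-diphenylcyclobutane-1,3-dicarboxylate
Product: 14 (1α,2β,3α,4β)-N1,N3-dimethoxy-N1,N3-dimethyl-2,4-diphenylcyclobutane-1,3-dicarboxamide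
Conditions: MeNH(OMe)·HCl, i-PrMgCl, THF, −20 → 0 °C
Reagents that add atoms: N,O-dimethylhydroxylamine hydrochloride, CNOC.Cl
Why: Direct aminolysis of methyl esters by the chloromagnesium amide of N,O-dimethylhydroxylamine (Weinreb amide formation); any α-epimerisation is harmless because the all-trans isomer is already the stable one.

Step 10
Reactants: 15 4-bromobenzene-1,3-diol (4-bromoresorcinol)
Product: 16 1-bromo-2,4-bis(methoxymethoxy)benzene
Conditions: MOMCl, i-Pr2NEt, CH2Cl2, 0 → 20 °C
Reagents that add atoms: chloromethyl methyl ether, COCCl
Why: O-Alkylation of both phenols to acetals that survive organolithium reagents and leave in dilute acid.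

Step 11
Reactants: 14 (1α,2β,3α,4β)-N1,N3-dimethoxy-N1,N3-dimethyl-2,4-diphenylcyclobutane-1,3-dicarboxamide; 16 1-bromo-2,4-bis(methoxymethoxy)benzene
Product: 18 [(1α,2β,3α,4β)-2,4-diphenylcyclobutane-1,3-diyl]bis{[2,4-bis(methoxymethoxy)phenyl]methanone}, via 2,4-bis(methoxymethoxy)phenyllithium 17 (not isolated)
Conditions: 16 (3 equiv), n-BuLi, THF, −78 °C; then 14, −78 → 0 °C; aq. NH4Cl
Reagents that add atoms: n-butyllithium, [Li]CCCC (lithium of 17 only)
Why: Bromine–lithium exchange followed by the Weinreb ketone synthesis; the chelated tetrahedral adducts persist until the quench, so each amide should give a ketone without over-addition, and the ortho acetal oxygen stabilises the aryllithium.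

Step 12
Reactants: 18 [(1α,2β,3α,4β)-2,4-diphenylcyclobutane-1,3-diyl]bis{[2,4-bis(methoxymethoxy)phenyl]methanone}
Product: 19 [(1α,2β,3α,4β)-2,4-diphenylcyclobutane-1,3-diyl]bis[(2,4-dihydroxyphenyl)methanone]
Conditions: HCl (3 M aq.), MeOH, 50 °C
Reagents that add atoms: none
Why: Acid-catalysed acetal exchange with methanol removes the four methoxymethyl groups; the ring centres are in their thermodynamic all-trans arrangement, so acid-promoted enolisation cannot change them.

## Compound list

1 | dimethyl 3-oxopentanedioate (dimethyl 3-oxoglutarate) | COC(=O)CC(=O)CC(=O)OC | starting material
2 | dimethyl 2-diazo-3-oxopentanedioate | COC(=O)CC(=O)C(=[N+]=[N-])C(=O)OC | intermediate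
3 | dimethyl (Z)-2-diazo-3-[(triisopropylsilyl)oxy]pent-3-enedioate | COC(=O)/C=C(\O[Si](C(C)C)(C(C)C)C(C)C)C(=[N+]=[N-])C(=O)OC | intermediate
4 | benzyl bromide | BrCc1ccccc1 | starting material
5 | benzyldimethylsulfonium tetrafluoroborate | C[S+](C)Cc1ccccc1.F[B-](F)(F)F | intermediate
6 | dimethylsulfonium benzylide | C[S+](C)[CH-]c1ccccc1 | intermediate
7 | dimethyl (3R*,4S*)-4-phenyl-2-[(triisopropylsilyl)oxy]cyclobut-1-ene-1,3-dicarboxylate (trans, racemic) | COC(=O)C1=C(O[Si](C(C)C)(C(C)C)C(C)C)[C@H](C(=O)OC)[C@H]1c1ccccc1 | intermediate
8 | tetrabutylammonium trans-2,4-bis(methoxycarbonyl)-3-phenylcyclobut-1-en-1-olate (racemic) | COC(=O)C1=C([O-])[C@H](C(=O)OC)[C@H]1c1ccccc1.CCCC[N+](CCCC)(CCCC)CCCC | intermediate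
9 | dimethyl (3R*,4S*)-4-phenyl-2-{[(trifluoromethyl)sulfonyl]oxy}cyclobut-1-ene-1,3-dicarboxylate (trans, racemic) | COC(=O)C1=C(OS(=O)(=O)C(F)(F)F)[C@H](C(=O)OC)[C@H]1c1ccccc1 | intermediate
10 | phenylboronic acid | OB(O)c1ccccc1 | starting material
11 | dimethyl (3R*,4S*)-2,4-diphenylcyclobut-1-ene-1,3-dicarboxylate (trans, racemic) | COC(=O)C1=C(c2ccccc2)[C@H](C(=O)OC)[C@H]1c1ccccc1 | intermediate
12 | dimethyl (1α,2α,3β,4α)-2,4-diphenylcyclobutane-1,3-dicarboxylate (meso; C1 ester cis to both phenyls, C3 ester trans to both) | COC(=O)[C@@H]1[C@H](c2ccccc2)[C@@H](C(=O)OC)[C@@H]1c1ccccc1 | intermediate
13 | dimethyl (1α,2β,3α,4β)-2,4-diphenylcyclobutane-1,3-dicarboxylate (all-trans, meso) | COC(=O)[C@H]1[C@H](c2ccccc2)[C@@H](C(=O)OC)[C@@H]1c1ccccc1 | intermediate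
14 | (1α,2β,3α,4β)-N1,N3-dimethoxy-N1,N3-dimethyl-2,4-diphenylcyclobutane-1,3-dicarboxamide | CON(C)C(=O)[C@H]1[C@H](c2ccccc2)[C@@H](C(=O)N(C)OC)[C@@H]1c1ccccc1 | intermediate
15 | 4-bromobenzene-1,3-diol (4-bromoresorcinol) | Oc1ccc(Br)c(O)c1 | starting material
16 | 1-bromo-2,4-bis(methoxymethoxy)benzene | COCOc1ccc(Br)c(OCOC)c1 | intermediate
17 | [2,4-bis(methoxymethoxy)phenyl]lithium | [Li]c1ccc(OCOC)cc1OCOC | intermediate
18 | [(1α,2β,3α,4β)-2,4-diphenylcyclobutane-1,3-diyl]bis{[2,4-bis(methoxymethoxy)phenyl]methanone} | O=C(c1ccc(OCOC)cc1OCOC)[C@H]1[C@H](c2ccccc2)[C@@H](C(=O)c2ccc(OCOC)cc2OCOC)[C@@H]1c1ccccc1 | intermediate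
19 | [(1α,2β,3α,4β)-2,4-diphenylcyclobutane-1,3-diyl]bis[(2,4-dihydroxyphenyl)methanone] | O=C(c1ccc(O)cc1O)[C@H]1[C@H](c2ccccc2)[C@@H](C(=O)c2ccc(O)cc2O)[C@@H]1c1ccccc1 | target

## Step count and least certain steps

Total: 12 steps. Longest linear sequence: 10 steps (1 → 2 → 3 → 7 → 9 → 11 → 12 → 13 → 14 → 18 → 19); steps 3 and 10 are side branches.

**Step 4 (key step, the one new method of the route).**
- What may go wrong: the ylide may attack the carbene carbon and not the vinylogous carbon, which ends in an alkene after loss of dimethyl sulfide. The extra ester on the vinylogous carbon makes that site more hindered and less cation-like than in the known cases, which favours this diversion. The semi-stabilised ylide may also be consumed by Sommelet–Hauser rearrangement or self-condensation before the carbene is formed, and 3 may cyclise to a pyrazole on standing.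

**Step 7.**
- What may go wrong: poor facial selectivity. If hydrogen is delivered to the face that carries the C4 phenyl (anti to the C3 ester), the two phenyl groups end up trans, and no later epimerisation can repair that.
- Fallback: it sets out from 9 and comes back at 13. It reverses the roles, so that the phenyl group and not hydrogen is the incoming group at C2. Reduction of the enol triflate (Pd(OAc)2, PPh3, HCO2H, Et3N, DMF, 20 °C) gives dimethyl (3S*,4S*)-4-phenylcyclobut-1-ene-1,3-dicarboxylate F1. [Rh(OH)(cod)]2-catalysed conjugate addition of 10 (dioxane/H2O, 20–40 °C) then forms the C2–phenyl bond. If reagents prefer the face anti to the C3 ester, which is the very preference that would spoil step 7, the phenyl group now arrives cis to the C4 phenyl. The product is 12, 13 or both (they differ only at C1), and step 8 carries the mixture to 13.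

**Step 5.**
- What may go wrong: cleavage of the strained β-keto diester enolate 8 by attack of fluoride or adventitious hydroxide at the ring carbonyl (retro-Claisen ring opening), while sulfonylation of this stabilised, weakly nucleophilic enolate is slow.
- Fallback: it sets out from 7 and comes back at 9, and avoids a free enolate altogether. Acidic desilylation (HF·pyridine, THF, 0 °C) gives neutral dimethyl 2-oxo-4-phenylcyclobutane-1,3-dicarboxylate F2, which is isolated and then triflated on oxygen with Tf2O and 2,6-di-tert-butyl-4-methylpyridine (CH2Cl2, −78 °C) to give 9.

**Step 11.**
- What may go wrong: proton transfer from the α-C–H of the hindered amide to the aryllithium (enolisation) in place of addition, or addition stopping after the first amide.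
- Fallback: it sets out from 14 and comes back at 18, and uses the more electrophilic aldehyde. LiAlH4 (THF, −78 → 0 °C) reduces both Weinreb amides to (1α,2β,3α,4β)-2,4-diphenylcyclobutane-1,3-dicarbaldehyde F3. Addition of 17 (from 16 and n-BuLi, THF, −78 °C) gives [(1α,2β,3α,4β)-2,4-diphenylcyclobutane-1,3-diyl]bis{[2,4-bis(methoxymethoxy)phenyl]methanol} F4 as a mixture of carbinol epimers. Dess–Martin periodinane (CH2Cl2, NaHCO3) oxidises it to 18.

## Further compounds

F1 | step 7 | dimethyl (3S*,4S*)-4-phenylcyclobut-1-ene-1,3-dicarboxylate (trans, racemic) | COC(=O)C1=C[C@H](C(=O)OC)[C@H]1c1ccccc1
F2 | step 5 | dimethyl 2-oxo-4-phenylcyclobutane-1,3-dicarboxylate (both esters trans to phenyl, meso) | COC(=O)[C@H]1C(=O)[C@@H](C(=O)OC)[C@@H]1c1ccccc1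
F3 | step 11 | (1α,2β,3α,4β)-2,4-diphenylcyclobutane-1,3-dicarbaldehyde | O=C[C@H]1[C@H](c2ccccc2)[C@@H](C=O)[C@@H]1c1ccccc1
F4 | step 11 | [(1α,2β,3α,4β)-2,4-diphenylcyclobutane-1,3-diyl]bis{[2,4-bis(methoxymethoxy)phenyl]methanol} (carbinol epimers) | OC(c1ccc(OCOC)cc1OCOC)[C@H]1[C@H](c2ccccc2)[C@@H](C(O)c2ccc(OCOC)cc2OCOC)[C@@H]1c1ccccc1
A1 | alternative 1 | [(1α,2β,3α,4β)-2,4-diethynylcyclobutane-1,3-diyl]bis[(2,4-dimethoxyphenyl)methanone] | O=C(c1ccc(OC)cc1OC)[C@H]1[C@H](C#C)[C@@H](C(=O)c2ccc(OC)cc2OC)[C@@H]1C#C
A2 | alternative 1 | buta-1,3-diene | C=CC=C
A3 | alternative 1 | [(1α,2β,3α,4β)-2,4-di(cyclohexa-1,4-dien-1-yl)cyclobutane-1,3-diyl]bis[(2,4-dimethoxyphenyl)methanone] | O=C(c1ccc(OC)cc1OC)[C@H]1[C@H](C2=CCC=CC2)[C@@H](C(=O)c2ccc(OC)cc2OC)[C@@H]1C1=CCC=CC1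
A4 | alternative 2 | cis-N1,N3-di(quinolin-8-yl)cyclobutane-1,3-dicarboxamide | O=C(Nc1cccc2cccnc12)[C@H]1C[C@@H](C(=O)Nc2cccc3cccnc23)C1
A5 | alternative 2 | iodobenzene | Ic1ccccc1
A6 | alternative 2 | all-cis-2,4-diphenyl-N1,N3-di(quinolin-8-yl)cyclobutane-1,3-dicarboxamide | O=C(Nc1cccc2cccnc12)[C@H]1[C@@H](c2ccccc2)[C@@H](C(=O)Nc2cccc3cccnc23)[C@H]1c1ccccc1
A7 | alternative 3 | ethyl 2,3-diphenylcycloprop-2-ene-1-carboxylate | CCOC(=O)C1C(c2ccccc2)=C1c1ccccc1
A8 | alternative 3 | ethyl diazoacetate | CCOC(=O)C=[N+]=[N-]
A9 | alternative 3 | diethyl 1,3-diphenylbicyclo[1.1.0]butane-2,4-dicarboxylate (exo,exo isomer) | CCOC(=O)[C@H]1[C@]2(c3ccccc3)[C@@H](C(=O)OCC)[C@]12c1ccccc1
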